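Ring A (C1–C4 plus the ring-fusion atoms C5 and C10) is closed onto a preformed, enantioenriched ring B by a sulfone-mediated [3+3] annulation with methyl vinyl ketone. In ring B sulfone 9 the unit C1–C10=C5 is a masked 1,3-dinucleophile: the α-sulfonyl carbon C1 adds to the enone (bond C1–C2) and the γ-carbon C5 of the same allyl anion then attacks the ketone (bond C4–C5), which installs the methyl-bearing quaternary C5 and a C4 methyl carbinol that becomes the ring A olefin. Ring B arises from a catalytic asymmetric Diels–Alder reaction; the cyclopentenone is attached last by aldol condensation and face-selective hydrogenation.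

Key step: step 7

Remark on numbering: decalin atoms are C1–C10 (ring A = C1, C2, C3, C4, C5, C10; ring B = C5 to C10). C4 carries the vinylic methyl, C5 is the quaternary ring-fusion carbon, C8 the quaternary carbon bearing C11, C9 the CH(CH3) next to C10. The cyclopentenone is C1′ (CH) to C5′ (carbinol).

Assumption: the facial sense of the two reagent-controlled steps (4 and 15) is taken from the accepted transition-state models; both chiral reagents exist in either enantiomeric form.

Step 1
Reactants: 1 methyl vinyl ketone; 2 acetaldehyde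
Product: 3 3-(1-hydroxyethyl)but-3-en-2-one (racemic)
Conditions: DABCO (20 mol%), 2 (3 equiv), THF, 0 °C to rt
Reagents that add atoms: none
Why: Morita–Baylis–Hillman reaction, in which DABCO adds to the enone and the resulting enolate captures acetaldehyde before the amine is expelled; the carbinol centre is racemic and is erased in step 2.

Step 2
Reactants: 3 3-(1-hydroxyethyl)but-3-en-2-one
Product: 4 (2E)-2-acetylbut-2-en-1-yl acetate
Conditions: Ac2O, Et3N, DMAP (cat.), CH2Cl2, 0 °C; then DABCO (20 mol%), THF, 50 °C
Reagents that add atoms: acetic anhydride, CC(=O)OC(C)=O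
Why: O-acetylation followed by DABCO-mediated double SN2′ allylic transposition should equilibrate the secondary acetate to the conjugated primary acetate, the (E)-isomer (ethylidene methyl syn to CH2OAc) being the thermodynamic one.

Step 3
Reactants: 4 (2E)-2-acetylbut-2-en-1-yl acetate
Product: 5 (2Z)-2-ethylidene-3-methylbut-3-en-1-yl acetate
Conditions: Ph3PCH3Br, KN(SiMe3)2, THF, 0 °C; then 4, −78 to 0 °C
Reagents that add atoms: methylenetriphenylphosphorane, C=P(c1ccccc1)(c1ccccc1)c1ccccc1
Why: Wittig methylenation of the ketone, which at low temperature should outrun attack of the ylide on the acetate, gives the 2,3-disubstituted diene with the trisubstituted olefin geometry intact (the descriptor changes to Z only by priority).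

Step 4
Reactants: 5 (2Z)-2-ethylidene-3-methylbut-3-en-1-yl acetate; 6 methacrolein
Product: 7 [(5S,6R)-5-formyl-2,5,6-trimethylcyclohex-1-en-1-yl]methyl acetate
Conditions: (S)-o-tolyl-oxazaborolidine·HNTf2 (10 mol%), 6 (3 equiv), CH2Cl2, −78 °C
Reagents that add atoms: none
Why: Catalytic enantioselective Diels–Alder reaction in which the protonated oxazaborolidine activates methacrolein: the terminal methyl of the diene directs the formyl-bearing carbon next to it, the endo-formyl transition state places CHO cis to that methyl (setting quaternary C8 and C9 relative to each other), and the catalyst shields one enal face to fix their absolute configuration.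

Step 5
Reactants: 7 [(5S,6R)-5-formyl-2,5,6-trimethylcyclohex-1-en-1-yl]methyl acetate
Product: 8 [(5S,6R)-5-(dimethoxymethyl)-2,5,6-trimethylcyclohex-1-en-1-yl]methyl acetate
Conditions: HC(OMe)3, MeOH, PPTS (cat.), rt
Reagents that add atoms: trimethyl orthoformate, COC(OC)OC
Why: Acid-catalysed acetalisation with the orthoformate as water scavenger masks the hindered aldehyde for the carbanion, reduction and dehydration steps; the allylic acetate is untouched.

Step 6
Reactants: 8 [(5S,6R)-5-(dimethoxymethyl)-2,5,6-trimethylcyclohex-1-en-1-yl]methyl acetate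
Product: 9 ({[(5S,6S)-5-(dimethoxymethyl)-2,5,6-trimethylcyclohex-1-en-1-yl]methyl}sulfonyl)benzene
Conditions: Pd(PPh3)4 (5 mol%), PhSO2Na, THF–DMSO, 40 °C
Reagents that add atoms: sodium benzenesulfinate, [Na+].[O-]S(=O)c1ccccc1
Why: Tsuji–Trost allylic substitution: ionisation of the primary allylic acetate gives a π-allyl palladium complex that the sulfinate attacks through sulfur at the less hindered CH2 terminus, keeping the tetrasubstituted olefin in place (the C9 descriptor becomes S only because sulfur raises the priority of its neighbour).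

Step 7
Reactants: 9 ({[(5S,6S)-5-(dimethoxymethyl)-2,5,6-trimethylcyclohex-1-en-1-yl]methyl}sulfonyl)benzene; 1 methyl vinyl ketone
Product: 11 (5S,6S,8aS)-6-(dimethoxymethyl)-1,5,6,8a-tetramethyl-4-(phenylsulfonyl)-1,2,3,5,6,7,8,8a-octahydronaphthalen-1-ol, via Michael adduct 10 (not isolated)
Conditions: LiN(SiMe3)2 (1.1 equiv), THF–DMPU, −78 °C; 1 (1.2 equiv), −78 to 0 °C; AcOH quench at −78 °C
Reagents that add atoms: none
Why: Deprotonation α to sulfur gives the 1-sulfonylallyl anion spanning C1–C10–C5, which adds to methyl vinyl ketone through its unhindered α-carbon (Michael addition, C1–C2); proton transfer from the still acidic C1–H to the ketone enolate regenerates the allyl anion, whose γ-carbon C5 attacks the ketone carbonyl (vinylogous aldol, C4–C5), the closest known reaction type being the Michael–aldol [3+3] annulation of allylic sulfone carbanions with enones. Ring A closes in a 6-exo-trig mode onto the C=O with the allyl unit inside the new ring; α-attack on the carbonyl would give a cyclobutane and should not compete. The new quaternary centre C5 is controlled by the C9 methyl, which sits pseudoaxial on the β face to avoid allylic strain with the sulfonylated C1 substituent, so the tether delivers C4 to the α face and leaves the C5 methyl β, cis to the C9 methyl; the C4 carbinol configuration is irrelevant because C4 becomes sp2 in step 10. The step needs 1,4- over 1,2-addition and α- over γ-attack in the first bond, secured by the DMPU-solvated lithium counter-ion and the fully substituted γ-terminus; keeping the mixture at or below 0 °C and quenching cold limits retro-aldol opening.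

Step 8
Reactants: 11 (5S,6S,8aS)-6-(dimethoxymethyl)-1,5,6,8a-tetramethyl-4-(phenylsulfonyl)-1,2,3,5,6,7,8,8a-octahydronaphthalen-1-ol
Product: 12 (5R,6S,8aS)-6-(dimethoxymethyl)-1,5,6,8a-tetramethyl-1,2,3,5,6,7,8,8a-octahydronaphthalen-1-ol
Conditions: 6% Na/Hg, MeOH–THF, −20 °C
Reagents that add atoms: none
Why: Electron-transfer desulfonylation of the vinyl sulfone (loss of sulfinate, then protonation of the vinyl anion) should replace C–S by C–H without moving the C1=C10 double bond; acetal and tertiary alcohol are inert.

Step 9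
Reactants: 12 (5R,6S,8aS)-6-(dimethoxymethyl)-1,5,6,8a-tetramethyl-1,2,3,5,6,7,8,8a-octahydronaphthalen-1-ol
Product: 13 (4aS,5R,6S,8aS)-6-(dimethoxymethyl)-1,5,6,8a-tetramethyldecahydronaphthalen-1-ol
Conditions: [Ir(cod)(PCy3)(py)]PF6 (5 mol%), H2 (1 atm), CH2Cl2, rt
Reagents that add atoms: none
Why: Hydroxyl-directed homogeneous hydrogenation: the cationic iridium binds the C4 hydroxyl (expected axial and α after the chair-like closure) and adds H2 to the α face of C1=C10, the β face being blocked by the C5 and C9 methyls, which should set C10–H trans to the angular methyl.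

Step 10
Reactants: 13 (4aS,5R,6S,8aS)-6-(dimethoxymethyl)-1,5,6,8a-tetramethyldecahydronaphthalen-1-ol
Product: 14 (1R,2S,4aS,8aS)-2-(dimethoxymethyl)-1,2,4a,5-tetramethyl-1,2,3,4,4a,7,8,8a-octahydronaphthalene
Conditions: SOCl2, pyridine, CH2Cl2, 0 °C
Reagents that add atoms: none
Why: Chlorosulfite formation and pyridine-mediated anti elimination of the axial tertiary leaving group with the axial C3 hydrogen should give the endocyclic trisubstituted C3=C4 olefin in preference to the exocyclic methylene isomer.

Step 11
Reactants: 14 (1R,2S,4aS,8aS)-2-(dimethoxymethyl)-1,2,4a,5-tetramethyl-1,2,3,4,4a,7,8,8a-octahydronaphthalene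
Product: 15 (1R,2S,4aS,8aS)-1,2,4a,5-tetramethyl-1,2,3,4,4a,7,8,8a-octahydronaphthalene-2-carbaldehyde
Conditions: PPTS, acetone–H2O, 50 °C
Reagents that add atoms: water, O
Why: Mild acid-catalysed acetal hydrolysis releases the non-enolisable aldehyde without isomerising the trisubstituted olefin.

Step 12
Reactants: 16 methyl cyclopent-3-ene-1-carboxylate
Product: 17 methyl 3,4-dihydroxycyclopentane-1-carboxylate (cis-diol)
Conditions: OsO4 (2 mol%), N-methylmorpholine N-oxide, acetone–H2O, rt
Reagents that add atoms: N-methylmorpholine N-oxide, C[N+]1([O-])CCOCC1; water, O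
Why: Catalytic syn-dihydroxylation of the only olefin; the diol stereochemistry is irrelevant because both carbinols are oxidised next.

Step 13
Reactants: 17 methyl 3,4-dihydroxycyclopentane-1-carboxylate
Product: 18 methyl 3-hydroxy-4-oxocyclopent-2-ene-1-carboxylate
Conditions: (COCl)2, DMSO, CH2Cl2, −78 °C; Et3N, −78 °C to rt
Reagents that add atoms: none
Why: Twofold Swern oxidation gives the 1,2-diketone, which should rest as its enol; the dione is symmetric, so only one enol constitution exists.

Step 14
Reactants: 18 methyl 3-hydroxy-4-oxocyclopent-2-ene-1-carboxylate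
Product: 19 methyl 3-methoxy-4-oxocyclopent-2-ene-1-carboxylate (racemic)
Conditions: Me3SiCHN2, MeOH–toluene, 0 °C
Reagents that add atoms: (trimethylsilyl)diazomethane, C[Si](C)(C)C=[N+]=[N-]
Why: O-methylation of the acidic enol by the diazoalkane gives the 2-methoxy enone; C1 is still epimerisable and is fixed in step 15.

Step 15
Reactants: 19 methyl 3-methoxy-4-oxocyclopent-2-ene-1-carboxylate
Product: 20 methyl (1S)-1-hydroxy-3-methoxy-4-oxocyclopent-2-ene-1-carboxylate
Conditions: NaN(SiMe3)2 (1.05 equiv), THF, −78 °C; (+)-(camphorsulfonyl)oxaziridine; AcOH quench at −78 °C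
Reagents that add atoms: (+)-(camphorsulfonyl)oxaziridine, CC1(C)C2CCC13CS(=O)(=O)N4OC34C2
Why: Reagent-controlled electrophilic enolate hydroxylation: the doubly activated C1–H (α to the ester, vinylogous to the ketone) is removed selectively, and the chiral N-sulfonyloxaziridine transfers oxygen to the ester α-carbon (the enone α-carbon is fully substituted) from one enantiotopic face to set the tertiary carbinol; the cold quench avoids retro-aldol racemisation.

Step 16
Reactants: 20 methyl (1S)-1-hydroxy-3-methoxy-4-oxocyclopent-2-ene-1-carboxylate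
Product: 21 methyl (1S)-3-methoxy-4-oxo-1-[(trimethylsilyl)oxy]cyclopent-2-ene-1-carboxylate
Conditions: Me3SiCl, imidazole, DMF, rt
Reagents that add atoms: chlorotrimethylsilane, C[Si](C)(C)Cl
Why: Silylation of the tertiary hydroxyl blocks retro-aldol opening during the enolate chemistry of step 17.

Step 17
Reactants: 21 methyl (1S)-3-methoxy-4-oxo-1-[(trimethylsilyl)oxy]cyclopent-2-ene-1-carboxylate; 15 (1R,2S,4aS,8aS)-1,2,4a,5-tetramethyl-1,2,3,4,4a,7,8,8a-octahydronaphthalene-2-carbaldehyde
Product: 24 methyl (1R,5Z)-1-hydroxy-3-methoxy-4-oxo-5-{[(1R,2S,4aS,8aS)-1,2,4a,5-tetramethyl-1,2,3,4,4a,7,8,8a-octahydronaphthalen-2-yl]methylidene}cyclopent-2-ene-1-carboxylate, via aldol adduct 22 (not isolated), via silyl ether enone 23 (not isolated)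
Conditions: LiN(i-Pr)2, THF, −78 °C; 15; MsCl, −78 to 0 °C; DBU, rt; 1 M HCl–THF, 0 °C
Reagents that add atoms: none
Why: Directed aldol condensation: the only enolisable position of 21 (C5, α′ to the ketone) is deprotonated, the enolate adds to non-enolisable aldehyde 15, in situ mesylation and E1cB elimination give the exocyclic enone, and the acidic work-up removes the silyl group; the carbinol centre is untouched (its descriptor becomes R only through the priority change).

Step 18
Reactants: 24 methyl (1R,5Z)-1-hydroxy-3-methoxy-4-oxo-5-{[(1R,2S,4aS,8aS)-1,2,4a,5-tetramethyl-1,2,3,4,4a,7,8,8a-octahydronaphthalen-2-yl]methylidene}cyclopent-2-ene-1-carboxylate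
Product: 25 Dysidenone B, methyl (1R,5S)-1-hydroxy-3-methoxy-4-oxo-5-{[(1R,2R,4aS,8aS)-1,2,4a,5-tetramethyl-1,2,3,4,4a,7,8,8a-octahydronaphthalen-2-yl]methyl}cyclopent-2-ene-1-carboxylate
Conditions: H2 (1 atm), 5% Pd/C, EtOAc, 0 °C, stopped after one equivalent
Reagents that add atoms: none
Why: Heterogeneous hydrogenation should reduce the conjugated exocyclic olefin faster than the electron-rich methoxy-enone olefin and the hindered ring A olefin, with hydrogen arriving on the face of the small, surface-binding hydroxyl and anti to the ester, which places the C1′ hydrogen cis to OH and sets the last stereocentre.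

Compound list
1 | methyl vinyl ketone (but-3-en-2-one) | CC(=O)C=C | starting material
2 | acetaldehyde | CC=O | starting material
3 | 3-(1-hydroxyethyl)but-3-en-2-one (racemic) | CC(O)C(=C)C(C)=O | intermediate
4 | (2E)-2-acetylbut-2-en-1-yl acetate | C/C=C(\COC(C)=O)C(C)=O | intermediate
5 | (2Z)-2-ethylidene-3-methylbut-3-en-1-yl acetate | C/C=C(\COC(C)=O)C(C)=C | intermediate
6 | methacrolein (2-methylprop-2-enal) | CC(=C)C=O | starting material
7 | [(5S,6R)-5-formyl-2,5,6-trimethylcyclohex-1-en-1-yl]methyl acetate | O=C[C@@]1(C)CCC(C)=C(COC(C)=O)[C@H]1C | intermediate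
8 | [(5S,6R)-5-(dimethoxymethyl)-2,5,6-trimethylcyclohex-1-en-1-yl]methyl acetate | COC(OC)[C@@]1(C)CCC(C)=C(COC(C)=O)[C@H]1C | intermediate
9 | ({[(5S,6S)-5-(dimethoxymethyl)-2,5,6-trimethylcyclohex-1-en-1-yl]methyl}sulfonyl)benzene | COC(OC)[C@@]1(C)CCC(C)=C(CS(=O)(=O)c2ccccc2)[C@H]1C | intermediate
10 | 5-[(5S,6S)-5-(dimethoxymethyl)-2,5,6-trimethylcyclohex-1-en-1-yl]-5-(phenylsulfonyl)pentan-2-one (Michael adduct, sulfonyl-bearing carbon undefined) | COC(OC)[C@@]1(C)CCC(C)=C(C(CCC(C)=O)S(=O)(=O)c2ccccc2)[C@H]1C | intermediate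
11 | (5S,6S,8aS)-6-(dimethoxymethyl)-1,5,6,8a-tetramethyl-4-(phenylsulfonyl)-1,2,3,5,6,7,8,8a-octahydronaphthalen-1-ol (C1 carbinol undefined) | COC(OC)[C@@]1(C)CC[C@]2(C)C(C)(O)CCC(S(=O)(=O)c3ccccc3)=C2[C@H]1C | intermediate
12 | (5R,6S,8aS)-6-(dimethoxymethyl)-1,5,6,8a-tetramethyl-1,2,3,5,6,7,8,8a-octahydronaphthalen-1-ol | COC(OC)[C@@]1(C)CC[C@]2(C)C(C)(O)CCC=C2[C@H]1C | intermediate
13 | (4aS,5R,6S,8aS)-6-(dimethoxymethyl)-1,5,6,8a-tetramethyldecahydronaphthalen-1-ol | COC(OC)[C@@]1(C)CC[C@]2(C)C(C)(O)CCC[C@H]2[C@H]1C | intermediate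
14 | (1R,2S,4aS,8aS)-2-(dimethoxymethyl)-1,2,4a,5-tetramethyl-1,2,3,4,4a,7,8,8a-octahydronaphthalene | COC(OC)[C@@]1(C)CC[C@]2(C)C(C)=CCC[C@H]2[C@H]1C | intermediate
15 | (1R,2S,4aS,8aS)-1,2,4a,5-tetramethyl-1,2,3,4,4a,7,8,8a-octahydronaphthalene-2-carbaldehyde | O=C[C@@]1(C)CC[C@]2(C)C(C)=CCC[C@H]2[C@H]1C | intermediate
16 | methyl cyclopent-3-ene-1-carboxylate | COC(=O)C1CC=CC1 | starting material
17 | methyl 3,4-dihydroxycyclopentane-1-carboxylate (cis-diol) | COC(=O)C1CC(O)C(O)C1 | intermediate
18 | methyl 3-hydroxy-4-oxocyclopent-2-ene-1-carboxylate | COC(=O)C1C=C(O)C(=O)C1 | intermediate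
19 | methyl 3-methoxy-4-oxocyclopent-2-ene-1-carboxylate (racemic) | COC(=O)C1C=C(OC)C(=O)C1 | intermediate
20 | methyl (1S)-1-hydroxy-3-methoxy-4-oxocyclopent-2-ene-1-carboxylate | COC(=O)[C@@]1(O)C=C(OC)C(=O)C1 | intermediate
21 | methyl (1S)-3-methoxy-4-oxo-1-[(trimethylsilyl)oxy]cyclopent-2-ene-1-carboxylate | COC(=O)[C@@]1(O[Si](C)(C)C)C=C(OC)C(=O)C1 | intermediate
22 | methyl (1R)-5-{hydroxy[(1R,2S,4aS,8aS)-1,2,4a,5-tetramethyl-1,2,3,4,4a,7,8,8a-octahydronaphthalen-2-yl]methyl}-3-methoxy-4-oxo-1-[(trimethylsilyl)oxy]cyclopent-2-ene-1-carboxylate (aldol adduct, two new centres undefined) | COC(=O)[C@@]1(O[Si](C)(C)C)C=C(OC)C(=O)C1C(O)[C@@]1(C)CC[C@]2(C)C(C)=CCC[C@H]2[C@H]1C | intermediate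
23 | methyl (1R,5Z)-3-methoxy-4-oxo-5-{[(1R,2S,4aS,8aS)-1,2,4a,5-tetramethyl-1,2,3,4,4a,7,8,8a-octahydronaphthalen-2-yl]methylidene}-1-[(trimethylsilyl)oxy]cyclopent-2-ene-1-carboxylate | COC(=O)[C@@]1(O[Si](C)(C)C)C=C(OC)C(=O)/C1=C\[C@@]1(C)CC[C@]2(C)C(C)=CCC[C@H]2[C@H]1C | intermediate
24 | methyl (1R,5Z)-1-hydroxy-3-methoxy-4-oxo-5-{[(1R,2S,4aS,8aS)-1,2,4a,5-tetramethyl-1,2,3,4,4a,7,8,8a-octahydronaphthalen-2-yl]methylidene}cyclopent-2-ene-1-carboxylate | COC(=O)[C@@]1(O)C=C(OC)C(=O)/C1=C\[C@@]1(C)CC[C@]2(C)C(C)=CCC[C@H]2[C@H]1C | intermediate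
25 | Dysidenone B, methyl (1R,5S)-1-hydroxy-3-methoxy-4-oxo-5-{[(1R,2R,4aS,8aS)-1,2,4a,5-tetramethyl-1,2,3,4,4a,7,8,8a-octahydronaphthalen-2-yl]methyl}cyclopent-2-ene-1-carboxylate | COC(=O)[C@@]1(O)C=C(OC)C(=O)[C@H]1C[C@@]1(C)CC[C@]2(C)C(C)=CCC[C@H]2[C@H]1C | target

Total step count: 18.
Longest linear sequence: 13 steps (steps 1–11, then 17 and 18); steps 12–16 form the convergent branch.

Steps most likely to fail

Step 7. The γ-selective closure onto the ketone builds a quaternary centre next to a tertiary alkoxide and is reversible, so the reaction may stall at the open Michael adduct or leak back by retro-aldol opening; base-induced polymerisation of the enone is a second loss channel. Fallback: starting from 9, the sequence is stopped after the conjugate addition and Michael adduct 10 is isolated. The ketone is then activated with Me2AlCl (CH2Cl2, −78 to 0 °C) so that the tetrasubstituted C5=C10 olefin attacks the carbonyl in an intramolecular carbonyl-ene (Prins-type) closure with loss of the acidified C1 proton, which returns to 11.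

Step 9. The hindered trisubstituted olefin may be reduced with poor facial selectivity, or may migrate toward C9 before it is reduced. Fallback: starting from 11, the olefin is avoided altogether. Single-electron conjugate reduction of the vinyl sulfone (SmI2, HMPA, MeOH, THF, −78 °C) should protonate C10 from the α face and give saturated sulfone F1; sodium amalgam in methanol then removes the sulfonyl group and the route is rejoined at 13.

Step 15. Oxygen may be transferred to the enone α-carbon instead of the ester α-carbon, the enantioselectivity may be insufficient, or the alkoxide may racemise by retro-aldol opening. Fallback: starting from 19, the sodium enolate is hydroxylated with achiral 2-(phenylsulfonyl)-3-phenyloxaziridine to give racemic alcohol F2. This is resolved with a carboxylesterase (pig liver esterase, phosphate buffer pH 7), which should hydrolyse the (R)-ester to acid F3 and leave the (S)-ester 20.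

Further compounds
F0 | step 7 | none | none
F1 | step 9 | (4aS,5R,6S,8aS)-6-(dimethoxymethyl)-1,5,6,8a-tetramethyl-4-(phenylsulfonyl)decahydronaphthalen-1-ol (C1 and C4 undefined) | COC(OC)[C@@]1(C)CC[C@]2(C)C(C)(O)CCC(S(=O)(=O)c3ccccc3)[C@H]2[C@H]1C
F2 | step 15 | methyl 1-hydroxy-3-methoxy-4-oxocyclopent-2-ene-1-carboxylate (racemic) | COC(=O)C1(O)C=C(OC)C(=O)C1
F3 | step 15 | (1R)-1-hydroxy-3-methoxy-4-oxocyclopent-2-ene-1-carboxylic acid | OC(=O)[C@]1(O)C=C(OC)C(=O)C1
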